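**Assumptions (one line):** commercial (R)-(−)-linalool of ≥95% ee is the C4 source; germacrane numbering (C1–C15) is used for locants in the macrocyclic names.

## Retrosynthetic overview

1. Target 28 ⇐ hemiketal 27 by MeOH exchange ⇐ transannular hemiketalisation of a C1 ketone with the C4 tertiary OH; the 1,4-epoxy (THF) bridge is made last.
2. Ten-membered carbocycle and 5E enol-lactone alkene ⇐ C5–C6 macrocyclising vinylogous Mukaiyama aldol of the intact butenolide onto a C5 aldehyde (proposed new step), then E1cB.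
3. Seco-aldehyde 22 ⇐ C7–C8 Ni/Cr coupling of 4-iodobutenolide 14 with aldehyde 9; C8 set by CBS reduction; tiglate installed early, acetate late.
4. Aldehyde 9 ⇐ (R)-linalool (C1–C5, C15; supplies C4) plus Brown (Z)-crotylation (C8–C10, C14; sets C10).
5. Ring order: butenolide (from 2-butyne-1,4-diol) → ten-membered carbocycle → THF methyl ketal.

## Route

**Step 1**
Reactants: 1, (R)-(−)-linalool
Product: 2, (2R)-2-methylpentane-1,2,5-triol
Conditions: O3, CH2Cl2/MeOH, −78 °C; then NaBH4, −78 → 23 °C
Reagents that add atoms: ozone, O=[O+][O-] (oxygens of the two new primary OH groups)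
Why: Exhaustive ozonolysis with reductive work-up cleaves both alkenes (acetone and formaldehyde lost) and leaves the C4 tertiary carbinol of linalool untouched.

**Step 2**
Reactants: 2
Product: 3, 3-[(4R)-2,2,4-trimethyl-1,3-dioxolan-4-yl]propan-1-ol
Conditions: Me2C(OMe)2, PPTS (cat.), acetone, 23 °C
Reagents that add atoms: 2,2-dimethoxypropane, COC(C)(C)OC
Why: Thermodynamic acetonide formation takes the 1,2-diol (five-membered dioxolane) and leaves the remote primary C1 hydroxyl free.

**Step 3**
Reactants: 3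
Product: 4, 3-[(4R)-2,2,4-trimethyl-1,3-dioxolan-4-yl]propanal
Conditions: (COCl)2, DMSO, CH2Cl2, −78 °C; Et3N
Reagents that add atoms: none
Why: Swern oxidation of a primary alcohol; there is no epimerisable centre and the acetonide is stable.

**Step 4**
Reactants: 4; 5, cis-2-butene
Product: 6, (3R,4R)-3-methyl-6-[(4R)-2,2,4-trimethyl-1,3-dioxolan-4-yl]hex-1-en-4-ol (syn)
Conditions: 5, n-BuLi, KOt-Bu, THF, −78 → −45 °C; (−)-Ipc2BOMe [(+)-α-pinene series]; BF3·OEt2; then 4, −78 °C; NaOH, H2O2
Reagents that add atoms: none beyond 5, delivered as (Z)-crotyl-B(Ipc)2, C/C=C\CB(C1CC2CC(C1C)C2(C)C)C1CC2CC(C1C)C2(C)C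
Why: Brown asymmetric crotylboration through a chair Zimmerman–Traxler transition state; the (+)-α-pinene-derived reagent adds to the aldehyde Si face and the Z-crotyl geometry gives the syn adduct, which fixes C10 as R (the C1 carbinol, R, is oxidised later).

**Step 5**
Reactants: 6
Product: 7, triethylsilyl ether of 6
Conditions: TESCl, imidazole, DMF, 0 °C
Reagents that add atoms: chlorotriethylsilane, CC[Si](Cl)(CC)CC
Why: Standard silylation of the secondary alcohol; the C1 oxygen stays masked so no C1 ketone exists before the macrocycle is closed.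

**Step 6**
Reactants: 7
Product: 8, (3R,4R)-3-methyl-4-(triethylsilyloxy)-6-[(4R)-2,2,4-trimethyl-1,3-dioxolan-4-yl]hexan-1-ol
Conditions: 9-BBN, THF, 23 °C; then NaOH, H2O2, 0 °C
Reagents that add atoms: hydrogen peroxide, OO
Why: Anti-Markovnikov hydroboration–oxidation of the only alkene places oxygen on C8.

**Step 7**
Reactants: 8
Product: 9, (3R,4R)-3-methyl-4-(triethylsilyloxy)-6-[(4R)-2,2,4-trimethyl-1,3-dioxolan-4-yl]hexanal
Conditions: Dess–Martin periodinane, NaHCO3, CH2Cl2, 23 °C
Reagents that add atoms: none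
Why: Buffered Dess–Martin oxidation; the aldehyde has an α-CH2, so C10 cannot epimerise.

**Step 8**
Reactants: 10, but-2-yne-1,4-diol
Product: 11, 4-(tert-butyldiphenylsilyloxy)but-2-yn-1-ol
Conditions: NaH (1.0 equiv), THF, 0 °C; TBDPSCl
Reagents that add atoms: tert-butylchlorodiphenylsilane, CC(C)(C)[Si](Cl)(c1ccccc1)c1ccccc1
Why: Monosilylation of a symmetric diol through its monosodium alkoxide.

**Step 9**
Reactants: 11
Product: 12, 4-(tert-butyldiphenylsilyloxy)but-2-yn-1-yl methyl carbonate
Conditions: ClCO2Me, pyridine, CH2Cl2, 0 °C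
Reagents that add atoms: methyl chloroformate, COC(=O)Cl
Why: Routine carbonate formation to activate the propargylic position.

**Step 10**
Reactants: 12
Product: 13, methyl 2-[(tert-butyldiphenylsilyloxy)methyl]buta-2,3-dienoate
Conditions: Pd2(dba)3·CHCl3 (2.5 mol %), PPh3, CO (10 atm), MeOH, 50 °C
Reagents that add atoms: carbon monoxide, [C-]#[O+]; methanol, CO
Why: Tsuji-type decarboxylative alkoxycarbonylation: SN2′ oxidative addition gives an allenyl-palladium species that inserts CO at the carbon bearing CH2OSi and is trapped by methanol.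

**Step 11**
Reactants: 13
Product: 14, 3-[(tert-butyldiphenylsilyloxy)methyl]-4-iodofuran-2(5H)-one
Conditions: I2, MeCN/H2O (15:1), 23 °C
Reagents that add atoms: iodine, II
Why: Iodolactonisation of the 2,3-allenoate: I+ adds to the central allene carbon (C7), the ester carbonyl closes on the CH2 terminus (C6) and the methyl group is lost.

**Step 12**
Reactants: 9; 14
Product: 15, 3-[(tert-butyldiphenylsilyloxy)methyl]-4-{(1RS,3R,4R)-1-hydroxy-3-methyl-4-(triethylsilyloxy)-6-[(4R)-2,2,4-trimethyl-1,3-dioxolan-4-yl]hexyl}furan-2(5H)-one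
Conditions: CrCl2 (5 equiv), NiCl2 (2 mol %), DMSO, 23 °C
Reagents that add atoms: none
Why: Nozaki–Hiyama–Kishi coupling forms C7–C8 chemoselectively at the aldehyde under non-basic conditions that tolerate the acidic butenolide CH2; C8 is formed as an epimer mixture and corrected in steps 13–14.

**Step 13**
Reactants: 15
Product: 16, the corresponding C8 ketone (4-acylbutenolide)
Conditions: Dess–Martin periodinane, NaHCO3, CH2Cl2, 0 °C
Reagents that add atoms: none
Why: Mild oxidation of the allylic-type alcohol converges both C8 epimers on one ketone.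

**Step 14**
Reactants: 16
Product: 17, the (1S)-alcohol (C8 S)
Conditions: (R)-Me-CBS (0.3 equiv), catecholborane, toluene, −78 °C
Reagents that add atoms: none
Why: Corey–Bakshi–Shibata reduction with the sp2 butenolide carbon as the large group and C9H2 as the small group; (R)-CBS gives the 8S carbinol by analogy with aryl alkyl ketones, and the lactone is not reduced at −78 °C.

**Step 15**
Reactants: 17; 18, tiglic acid
Product: 19, (1S,3R,4R)-1-{4-[(tert-butyldiphenylsilyloxy)methyl]-5-oxo-2,5-dihydrofuran-3-yl}-3-methyl-4-(triethylsilyloxy)-6-[(4R)-2,2,4-trimethyl-1,3-dioxolan-4-yl]hexyl (2E)-2-methylbut-2-enoate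
Conditions: 18, 2,4,6-trichlorobenzoyl chloride, Et3N, DMAP, toluene, 23 °C
Reagents that add atoms: none (acyl group from 18)
Why: Yamaguchi esterification acylates the hindered secondary alcohol with retention at C8 and without E/Z isomerisation of the tiglate.

**Step 16**
Reactants: 19
Product: 20, (1S,3R,4R,7R)-1-{4-[(tert-butyldiphenylsilyloxy)methyl]-5-oxo-2,5-dihydrofuran-3-yl}-4,7,8-trihydroxy-3,7-dimethyloctyl (2E)-2-methylbut-2-enoate
Conditions: CSA (cat.), MeOH, 23 °C
Reagents that add atoms: none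
Why: Acidic methanolysis removes the acetonide and the secondary TES ether, while the primary TBDPS ether, tiglate and butenolide survive.

**Step 17**
Reactants: 20
Product: 21, the 4,7,8-tris(triethylsilyl) ether of 20
Conditions: TESOTf, 2,6-lutidine, CH2Cl2, −78 → 0 °C
Reagents that add atoms: triethylsilyl triflate, CC[Si](CC)(CC)OS(=O)(=O)C(F)(F)F
Why: Exhaustive silylation (TESOTf is reactive enough for the tertiary C4 hydroxyl) sets up the selective oxidation of the primary ether.

**Step 18**
Reactants: 21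
Product: 22, (1S,3R,4R,7R)-1-{4-[(tert-butyldiphenylsilyloxy)methyl]-5-oxo-2,5-dihydrofuran-3-yl}-3,7-dimethyl-8-oxo-4,7-bis(triethylsilyloxy)octyl (2E)-2-methylbut-2-enoate
Conditions: (COCl)2, DMSO, CH2Cl2, −78 → −30 °C; Et3N
Reagents that add atoms: none
Why: Under Swern conditions a primary TES ether is cleaved and oxidised far faster than secondary or tertiary ones, giving the non-enolisable α-quaternary C5 aldehyde directly.

**Step 19**
Reactants: 22
Product: 23, (1R,4R,8S,10R)-13-(tert-butyldiphenylsilyloxy)-5-hydroxy-1,4-bis(triethylsilyloxy)-8-tigloyloxygermacr-7(11)-en-6,12-olide (mixture at C5/C6)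
Conditions: slow addition of 22 to TMSOTf (3 equiv), i-Pr2NEt (5 equiv), CH2Cl2 (1 mM final), −40 → 0 °C; then citric acid, MeOH, 0 °C
Reagents that add atoms: none (the O-TMS group is removed on work-up)
Why: Proposed new method: a macrocyclising vinylogous Mukaiyama aldol that forms C5–C6 and the ten-membered carbocycle. Soft enolisation turns the butenolide into an aromatic 2-silyloxyfuran whose only free nucleophilic carbon is C6 (C11 is substituted), and the silyl-activated, non-enolisable aldehyde is the only electrophile because C1 is kept as a silyl ether (no competing six-ring closure onto a C1 carbonyl); closure is helped by the gem-disubstituted C4 and the planar furan, and the new C5/C6 centres are erased in step 20. The closest known reactions are the intermolecular vinylogous Mukaiyama aldol of 2-silyloxyfurans with aldehydes and Lewis-acid-templated intramolecular vinylogous aldol macrolactone closures.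

**Step 20**
Reactants: 23
Product: 24, (1R,4R,8S,10R)-13-(tert-butyldiphenylsilyloxy)-1,4-bis(triethylsilyloxy)-8-tigloyloxygermacra-5E,7(11)-dien-6,12-olide
Conditions: MsCl, Et3N, CH2Cl2, 0 °C; then DBU, 23 °C
Reagents that add atoms: none (the mesylate is eliminated)
Why: Mesylation and E1cB elimination through the furanolate converge all diastereomers of 23; the mesylate is a much better leaving group than the C13 silyl ether, and the ring holds C4 cis to C7, which is the 5E geometry.

**Step 21**
Reactants: 24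
Product: 25, (1R,4R,8S,10R)-1,4,13-trihydroxy-8-tigloyloxygermacra-5E,7(11)-dien-6,12-olide
Conditions: HF·pyridine, pyridine, THF, 0 → 23 °C
Reagents that add atoms: none
Why: Buffered fluoride removes both TES ethers and the TBDPS ether without base, which protects the enol lactone and both esters.

**Step 22**
Reactants: 25
Product: 26, the 13-O-acetate of 25
Conditions: AcCl (1.1 equiv), 2,4,6-collidine, CH2Cl2, −78 °C
Reagents that add atoms: acetyl chloride, CC(=O)Cl
Why: Kinetic acylation selects the primary allylic C13 hydroxyl over the hindered secondary C1 and tertiary C4 hydroxyls.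

**Step 23**
Reactants: 26
Product: 27, (1S,4R,8S,10R)-13-acetoxy-1,4-epoxy-1-hydroxy-8-tigloyloxygermacra-5E,7(11)-dien-6,12-olide (bridged hemiketal)
Conditions: Dess–Martin periodinane, NaHCO3, CH2Cl2, 23 °C
Reagents that add atoms: none
Why: Oxidation of the C1 carbinol gives a γ-hydroxy ketone that closes transannularly to the THF hemiketal; C1 (S) is dictated by C4 (R) because only the cis-2,5-bridged tetrahydrofuran can span the ten-membered ring.

**Step 24**
Reactants: 27
Product: 28, Vernolide-B, (1S,4R,8S,10R)-13-acetoxy-1,4-epoxy-1-methoxy-8-tigloyloxygermacra-5E,7(11)-dien-6,12-olide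
Conditions: MeOH, HC(OMe)3, PPTS (cat.), 23 °C
Reagents that add atoms: methanol, CO
Why: Acid-catalysed hemiketal-to-methyl-ketal exchange in methanol; the bicyclic framework allows only the 1S configuration, and the conditions are too mild to cleave the esters or epimerise C10.

## Compound list

1 | (R)-(−)-linalool | C=C[C@](C)(O)CCC=C(C)C | starting material
2 | (2R)-2-methylpentane-1,2,5-triol | OC[C@](C)(O)CCCO | intermediate
3 | 3-[(4R)-2,2,4-trimethyl-1,3-dioxolan-4-yl]propan-1-ol | OCCC[C@]1(C)COC(C)(C)O1 | intermediate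
4 | 3-[(4R)-2,2,4-trimethyl-1,3-dioxolan-4-yl]propanal | O=CCC[C@]1(C)COC(C)(C)O1 | intermediate
5 | cis-2-butene | C/C=C\C | starting material
6 | (3R,4R)-3-methyl-6-[(4R)-2,2,4-trimethyl-1,3-dioxolan-4-yl]hex-1-en-4-ol | C=C[C@@H](C)[C@H](O)CC[C@]1(C)COC(C)(C)O1 | intermediate
7 | TES ether of 6 | C=C[C@@H](C)[C@H](O[Si](CC)(CC)CC)CC[C@]1(C)COC(C)(C)O1 | intermediate
8 | (3R,4R)-3-methyl-4-(triethylsilyloxy)-6-[(4R)-2,2,4-trimethyl-1,3-dioxolan-4-yl]hexan-1-ol | OCC[C@@H](C)[C@H](O[Si](CC)(CC)CC)CC[C@]1(C)COC(C)(C)O1 | intermediate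
9 | (3R,4R)-3-methyl-4-(triethylsilyloxy)-6-[(4R)-2,2,4-trimethyl-1,3-dioxolan-4-yl]hexanal | O=CC[C@@H](C)[C@H](O[Si](CC)(CC)CC)CC[C@]1(C)COC(C)(C)O1 | intermediate
10 | but-2-yne-1,4-diol | OCC#CCO | starting material
11 | 4-(tert-butyldiphenylsilyloxy)but-2-yn-1-ol | OCC#CCO[Si](c1ccccc1)(c1ccccc1)C(C)(C)C | intermediate
12 | 4-(tert-butyldiphenylsilyloxy)but-2-yn-1-yl methyl carbonate | COC(=O)OCC#CCO[Si](c1ccccc1)(c1ccccc1)C(C)(C)C | intermediate
13 | methyl 2-[(tert-butyldiphenylsilyloxy)methyl]buta-2,3-dienoate | C=C=C(CO[Si](c1ccccc1)(c1ccccc1)C(C)(C)C)C(=O)OC | intermediate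
14 | 3-[(tert-butyldiphenylsilyloxy)methyl]-4-iodofuran-2(5H)-one | O=C1OCC(I)=C1CO[Si](c1ccccc1)(c1ccccc1)C(C)(C)C | intermediate
15 | NHK adduct, C8 epimers (C10 R, C1 R, C4 R) | O=C1OCC(C(O)C[C@@H](C)[C@H](O[Si](CC)(CC)CC)CC[C@]2(C)COC(C)(C)O2)=C1CO[Si](c1ccccc1)(c1ccccc1)C(C)(C)C | intermediate
16 | C8 ketone (4-acylbutenolide) | O=C1OCC(C(=O)C[C@@H](C)[C@H](O[Si](CC)(CC)CC)CC[C@]2(C)COC(C)(C)O2)=C1CO[Si](c1ccccc1)(c1ccccc1)C(C)(C)C | intermediate
17 | (8S)-alcohol | O=C1OCC([C@@H](O)C[C@@H](C)[C@H](O[Si](CC)(CC)CC)CC[C@]2(C)COC(C)(C)O2)=C1CO[Si](c1ccccc1)(c1ccccc1)C(C)(C)C | intermediate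
18 | tiglic acid, (2E)-2-methylbut-2-enoic acid | C/C=C(\C)C(=O)O | starting material
19 | (8S)-tiglate, acetonide, C1-OTES | C/C=C(\C)C(=O)O[C@@H](C[C@@H](C)[C@H](O[Si](CC)(CC)CC)CC[C@]1(C)COC(C)(C)O1)C1=C(CO[Si](c2ccccc2)(c2ccccc2)C(C)(C)C)C(=O)OC1 | intermediate
20 | triol (C1, C4, C5 hydroxyls free) | C/C=C(\C)C(=O)O[C@@H](C[C@@H](C)[C@H](O)CC[C@@](C)(O)CO)C1=C(CO[Si](c2ccccc2)(c2ccccc2)C(C)(C)C)C(=O)OC1 | intermediate
21 | tris-TES ether | C/C=C(\C)C(=O)O[C@@H](C[C@@H](C)[C@H](O[Si](CC)(CC)CC)CC[C@@](C)(O[Si](CC)(CC)CC)CO[Si](CC)(CC)CC)C1=C(CO[Si](c2ccccc2)(c2ccccc2)C(C)(C)C)C(=O)OC1 | intermediate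
22 | C5 aldehyde (seco precursor) | C/C=C(\C)C(=O)O[C@@H](C[C@@H](C)[C@H](O[Si](CC)(CC)CC)CC[C@@](C)(O[Si](CC)(CC)CC)C=O)C1=C(CO[Si](c2ccccc2)(c2ccccc2)C(C)(C)C)C(=O)OC1 | intermediate
23 | (1R,4R,8S,10R)-13-(TBDPS-oxy)-5-hydroxy-1,4-bis(TES-oxy)-8-tigloyloxygermacr-7(11)-en-6,12-olide (C5/C6 mixture) | C/C=C(\C)C(=O)O[C@H]1C[C@@H](C)[C@H](O[Si](CC)(CC)CC)CC[C@@](C)(O[Si](CC)(CC)CC)C(O)C2OC(=O)C(CO[Si](c3ccccc3)(c3ccccc3)C(C)(C)C)=C21 | intermediate
24 | (1R,4R,8S,10R)-13-(TBDPS-oxy)-1,4-bis(TES-oxy)-8-tigloyloxygermacra-5E,7(11)-dien-6,12-olide | C/C=C(\C)C(=O)O[C@H]1C[C@@H](C)[C@H](O[Si](CC)(CC)CC)CC[C@@](C)(O[Si](CC)(CC)CC)/C=C2/OC(=O)C(CO[Si](c3ccccc3)(c3ccccc3)C(C)(C)C)=C21 | intermediate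
25 | (1R,4R,8S,10R)-1,4,13-trihydroxy-8-tigloyloxygermacra-5E,7(11)-dien-6,12-olide | C/C=C(\C)C(=O)O[C@H]1C[C@@H](C)[C@H](O)CC[C@@](C)(O)/C=C2/OC(=O)C(CO)=C21 | intermediate
26 | 13-O-acetate of 25 | C/C=C(\C)C(=O)O[C@H]1C[C@@H](C)[C@H](O)CC[C@@](C)(O)/C=C2/OC(=O)C(COC(C)=O)=C21 | intermediate
27 | (1S,4R,8S,10R)-13-acetoxy-1,4-epoxy-1-hydroxy-8-tigloyloxygermacra-5E,7(11)-dien-6,12-olide | C/C=C(\C)C(=O)O[C@H]1C[C@@H](C)[C@]2(O)CC[C@](C)(/C=C3/OC(=O)C(COC(C)=O)=C31)O2 | intermediate
28 | Vernolide-B | C/C=C(\C)C(=O)O[C@H]1C[C@@H](C)[C@]2(OC)CC[C@](C)(/C=C3/OC(=O)C(COC(C)=O)=C31)O2 | target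

## Summary

**Total steps:** 24 (20 on the main line plus 4 for iodobutenolide 14).
**Longest linear sequence:** 20 steps from (R)-linalool (steps 1–7 and 12–24).

**Three steps most likely to fail, with fallbacks:**

1. **Step 19 (proposed new macrocyclising vinylogous Mukaiyama aldol).** Risks are oligomerisation and transannular strain in the ten-membered closure. Fallback with known chemistry: close the ring at C7–C8 instead. Join the fragments first at C5–C6 by an intermolecular vinylogous Mukaiyama aldol of the 2-silyloxyfuran of 14 with a C5 aldehyde carrying C8 as a protected alcohol. Then unveil the C8 aldehyde and cyclise by intramolecular Ni/Cr (NHK) coupling, which is well precedented for ten-membered carbocycles. Finish with oxidation/CBS at C8, tigloylation and the same mesylate/DBU elimination.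

2. **Step 14 (CBS reduction of the 4-acylbutenolide).** Risks are modest selectivity and competing conjugate reduction. Fallback: skip the ketone. Separate the C8 epimers of 15, esterify the 8S epimer under Yamaguchi conditions, and convert the 8R epimer by Mitsunobu esterification with tiglic acid (inversion), so both converge on 19. Alternatively, set C8 during C–C bond formation with a chiral-sulfonamide-ligated asymmetric Ni/Cr coupling.

3. **Step 22 (selective acetylation of triol 25).** Risks are over-acylation at C1 or acyl migration. Fallback: an orthogonal sequence. Remove only the two TES ethers from 24 (PPTS, MeOH), oxidise C1 and form the methyl ketal with the C13 TBDPS ether still in place, then cleave the TBDPS ether (HF·pyridine) and acetylate the single remaining hydroxyl.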